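At the reading after 3.0 d you want X in larch, alder and elm, and you have two earlier runs to go on.

the same everywhere: D 0.050 M
- winter: E 0.34 equiv; Z 1 mM; run made earlier
- dusk: E 0.94 equiv; Z 1 mM; run made earlier
- larch: E 0.500 equiv; Z 1.00 mM; time 3.0 d
- alder: E 0.800 equiv; Z 1.00 mM; time 3.0 d
- elm: E 1.20 equiv; Z 1.00 mM; time 3.0 d

| run | time / h | X / % | D / % |
|---|---|---|---|
| winter | 4.00 | 1.0 | 88.0 |
| winter | 8.00 | 3.0 | 80.4 |
| winter | 15.0 | 3.6 | 71.7 |
| winter | 25.0 | 4.3 | 63.5 |
| winter | 48.0 | 2.3 | 52.7 |
| dusk | 10.0 | 13.1 | 57.7 |
| dusk | 20.0 | 14.0 | 42.2 |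
| dusk | 30.0 | 12.8 | 33.9 |
| dusk | 40.0 | 11.3 | 28.0 |
| dusk | 48.0 | 10.1 | 24.0 |

(standard deviation of a reading: 0.3 percentage points)

- X at the end, in percent of the D charged, for each flask in turn (larch, alder, elm)



My reckoning supposes that D takes up E to give a mono adduct Q and a by-product L, and that Q takes up a second E to give X and another L. X is then made at a rate that goes with E times Q and unmade at a rate that goes with X times L. The unmaking rate starts at nil and grows as L builds up, while the making rate shrinks as E falls. Once the two meet in a fast pre-equilibrium, the ratio X·L/(E·Q) stays level.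

Meanwhile the dusk run's D loss slowed from 0.0423 h⁻¹ of the charge over the first interval to 0.00500 h⁻¹ over the last, a factor of 8.46, as D and E both shrank.

To use dusk, you must first take out the D lost without E. By 48.0 h, winter's D loss plus the second E in X overdraws the E charged, which gives a floor for that loss:

winter D lost without E, at least: 15.6 %

I take this route as going with D squared. Summing D squared over time in each run scales the floor to dusk at 48.0 h:

dusk/winter sum: 0.533

dusk D lost without E, taken at that floor: 8.32 %

dusk, estimated, in percent of the D charged: E left 16.2 %, Q 57.6 %, L 77.8 %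

X·L/(E·Q) = 0.841

This is the balance quotient, a reading that carries the scatter. I commit to the rule that X at the end equals the quotient times E left times Q over L.

The forecast, holding that at excess E “D runs out, so decay stalls”, gives 2.3 %, 5.2 % and 19 %; larch, alder and elm give 2.94 %, 6.43 % and 13.6 %.

    2 D → J (k = 0.0876 M⁻¹ h⁻¹)
    Q + Z → G (k = 1.15 M⁻¹ h⁻¹)
    E + Q ⇌ X + L (K = 0.810, k = 4.63 M⁻¹ h⁻¹)
    D + E → Q + L (k = 1.52 M⁻¹ h⁻¹)

With the way back from X + L to E + Q taken away, X in alder goes from 6.43 % to 31.3 %, a rise of 25 percentage points. With the way back kept, alder holds E at 11.9 % of its own charge, Q at 56.0 % and L at 0.0352 M, and the quotient 0.841 gives X as 6.37 % against 6.43 %. Elm holds E at 19.7 % of its own charge, Q at 67.5 % and L at 0.0482 M, and the same quotient gives 13.9 % against 13.6 %.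

Readings and results were generated by integration for substances that don't exist; scatter was added.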